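**Plan**

- Retrosynthesis: remove the C17 methylene and the silyl groups, then cut ring D at C13–C16, ring C at C9–C11 and C8–C14 (Diels–Alder), the lactone at C8=C9 and O–C7, the two one-carbon arms (C9, C20) at C10, and last ring A at C1–C10 and C3–C4, down to 2,3-dimethylbut-2-ene and acrolein.
- Forward: ring A first (one-pot double ene reaction), then double alkylation at C10, spiro lactone by Knoevenagel condensation, ring C by cycloaddition, ring D by radical cyclization, enone methylene last.
- Enabling feature: in ring A the C1 oxygen, C10 and the exocyclic carbon C6 on C5 form a homoallylic alcohol array, C1(O)–C10–C5(–C6), next to the gem-dimethyl carbon C4. This is the imprint of a carbonyl-ene closure of C1–C10 that follows a conjugate ene reaction at C3–C4; the CH2OH on C5 is the hydroborated ene methylene.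
- Stereochemistry: C1 by reagent-controlled CBS reduction of a prochiral ketone; C5 by hydroboration anti to the axial groups on C10 and C4; C10 by oxidizing the less hindered of its two CH2OH groups; C8, C9, C11, C14 by the endo Diels–Alder reaction on the lactone face remote from the C5 arm; C13 by the bridging ring closure.

Key step: step 1

Remark (numbering): atom numbers follow the ent-kaurane skeleton of the target: C1 (OAc), C4 (CMe2), C5–C6 (CH–CH2OH), C7 (lactone C=O), C8 and C13 (bridgeheads), C9, C10 (spiro), C11 (OH), C12, C14 (OH), C15 (C=O), C16=C17, C20 (OCH2).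
Assumption: (1E,3E)-buta-1,3-diene-1,4-diyl diacetate is taken as a purchasable compound.

**Route**

Step 1
Reactants: 1 2,3-dimethylbut-2-ene; 2 acrolein (prop-2-enal)
Product: 4 rac-4,4-dimethyl-3-methylidenecyclohexan-1-ol, via 4,4,5-trimethylhex-5-enal 3 (not isolated)
Conditions: Me2AlCl (1.1 equiv), CH2Cl2, −78 °C to 0 °C; then 1 M HCl
Reagents that add atoms: none
Why: Me2AlCl-complexed acrolein acts as an enophile at its C=C bond: the tetrasubstituted alkene 1 attacks the β-carbon (forming C3–C4 and the quaternary gem-dimethyl carbon) while an allylic hydrogen shifts to the α-carbon, giving the aluminium-bound δ,ε-unsaturated aldehyde 3, whose 1,1-disubstituted alkene then attacks the complexed carbonyl (forming C1–C10) with transfer of a hydrogen from the remaining allylic methyl to oxygen, leaving the exocyclic C5=C6 methylene. The closest known reaction type is the Lewis-acid-promoted sequential ene annulation of enals and enones with alkylidene alkanes (conjugate ene reaction followed by intramolecular carbonyl-ene reaction). Ring A closes by a type 2 intramolecular carbonyl-ene reaction through a chair-like six-membered transition state, 6-exo-trig at the carbonyl carbon with both olefinic carbons inside the new ring. The only new stereocentre is the carbinol carbon C1, which forms as a racemate with no controlling element and needs none, because it is erased in step 2 and set again by the reagent in step 4. The step needs conjugate rather than carbonyl attack in the first ene reaction and a single ene pathway in each stage: the first is secured by the large LUMO coefficient at the β-carbon of the complexed enal toward an electron-rich tetrasubstituted alkene, the second by the substrate itself, since the four methyl groups of 1 are equivalent and in 3 the quaternary C4 leaves the lone allylic methyl as the only hydrogen donor.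

Step 2
Reactants: 4 rac-4,4-dimethyl-3-methylidenecyclohexan-1-ol
Product: 5 4,4-dimethyl-3-methylidenecyclohexan-1-one
Conditions: Dess–Martin periodinane, pyridine, CH2Cl2, 0 °C to rt
Reagents that add atoms: none
Why: Dess–Martin oxidation converts the secondary alcohol into the β,γ-unsaturated ketone under buffered conditions, which deletes the uncontrolled C1 centre; any conjugated enone formed by double-bond migration would still give the same dienolate in step 3.

Step 3
Reactants: 5 4,4-dimethyl-3-methylidenecyclohexan-1-one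
Product: 7 2,2-bis[(benzyloxy)methyl]-4,4-dimethyl-3-methylidenecyclohexan-1-one, via mono(benzyloxymethyl) ketone 6 (not isolated)
Conditions: NaH (2.5 equiv), BnOCH2Cl (2.4 equiv), Bu4NI (cat.), THF, 0 °C to rt
Reagents that add atoms: benzyl chloromethyl ether, ClCOCc1ccccc1
Why: Geminal α,α-dialkylation of an extended enolate: under equilibrating conditions the ketone gives the dienolate spanning O–C1–C10–C5–C6, which is C-alkylated at the doubly activated C10 by the chloromethyl ether (as the softer iodide formed in the flask), and the mono-ether 6 re-enolizes in the same sense and is alkylated again at C10, which removes the last acidic hydrogen there, fixes the exocyclic alkene and creates no stereocentre because the two new groups are identical.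

Step 4
Reactants: 7 2,2-bis[(benzyloxy)methyl]-4,4-dimethyl-3-methylidenecyclohexan-1-one
Product: 8 (1S)-2,2-bis[(benzyloxy)methyl]-4,4-dimethyl-3-methylidenecyclohexan-1-ol
Conditions: (R)-2-methyl-CBS-oxazaborolidine (0.2 equiv), BH3·SMe2, THF, −20 °C; then MeOH
Reagents that add atoms: none
Why: Corey–Bakshi–Shibata reduction of a prochiral ketone flanked by a CH2 group and a quaternary carbon: the (R)-oxazaborolidine–borane complex binds the ketone with the quaternary C10 side in the large-group position and delivers hydride to one face, which sets (S)-C1 by reagent control and with it the absolute configuration of the whole route.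

Step 5
Reactants: 8 (1S)-2,2-bis[(benzyloxy)methyl]-4,4-dimethyl-3-methylidenecyclohexan-1-ol
Product: 9 (1S)-2,2-bis[(benzyloxy)methyl]-4,4-dimethyl-3-methylidenecyclohexyl acetate
Conditions: Ac2O, Et3N, DMAP (cat.), CH2Cl2, rt
Reagents that add atoms: acetic anhydride, CC(=O)OC(C)=O
Why: DMAP-catalysed acylation of the hindered secondary alcohol installs the C1 acetate of the target, which is carried unchanged to the end.

Step 6
Reactants: 9 (1S)-2,2-bis[(benzyloxy)methyl]-4,4-dimethyl-3-methylidenecyclohexyl acetate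
Product: 11 (1S,3R)-2,2-bis[(benzyloxy)methyl]-3-(hydroxymethyl)-4,4-dimethylcyclohexyl acetate, via primary alkylborane 10 (not isolated)
Conditions: BH3·THF, THF, 0 °C to rt; then 30% H2O2, aq. NaOAc
Reagents that add atoms: hydrogen peroxide, OO
Why: Hydroboration–oxidation (syn, anti-Markovnikov) places boron on C6 and hydrogen on C5; in the chair with the acetate equatorial one face of the methylene group is blocked by the axial CH2OBn arm on C10 and the axial methyl on C4, so borane should add from the other face and give (R)-C5 with the new CH2OH equatorial and cis to the acetate, while buffered peroxide spares the ester.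

Step 7
Reactants: 11 (1S,3R)-2,2-bis[(benzyloxy)methyl]-3-(hydroxymethyl)-4,4-dimethylcyclohexyl acetate
Product: 12 (1S,3R)-2,2-bis[(benzyloxy)methyl]-3-{[tert-butyl(diphenyl)silyl]oxymethyl}-4,4-dimethylcyclohexyl acetate
Conditions: t-BuPh2SiCl, imidazole, CH2Cl2, rt
Reagents that add atoms: tert-butyl(chloro)diphenylsilane, CC(C)(C)[Si](Cl)(c1ccccc1)c1ccccc1
Why: Silylation of the only free alcohol with a bulky, acid-stable silyl chloride protects O6 and later adds bulk on the C5 side of the spiro lactone.

Step 8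
Reactants: 12 (1S,3R)-2,2-bis[(benzyloxy)methyl]-3-{[tert-butyl(diphenyl)silyl]oxymethyl}-4,4-dimethylcyclohexyl acetate
Product: 13 (1S,3R)-3-{[tert-butyl(diphenyl)silyl]oxymethyl}-2,2-bis(hydroxymethyl)-4,4-dimethylcyclohexyl acetate
Conditions: H2 (1 atm), Pd/C (palladium metal on carbon), EtOAc, rt
Reagents that add atoms: none
Why: Hydrogenolysis of both benzyl ethers on palladium metal frees the two CH2OH arms on C10; no alkene is present at this stage, and acetate and silyl ether are inert.

Step 9
Reactants: 13 (1S,3R)-3-{[tert-butyl(diphenyl)silyl]oxymethyl}-2,2-bis(hydroxymethyl)-4,4-dimethylcyclohexyl acetate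
Product: 14 (1S,2R,3R)-3-{[tert-butyl(diphenyl)silyl]oxymethyl}-2-formyl-2-(hydroxymethyl)-4,4-dimethylcyclohexyl acetate
Conditions: TEMPO (0.1 equiv), PhI(OAc)2 (1.05 equiv), CH2Cl2, 0 °C
Reagents that add atoms: none
Why: TEMPO/oxoammonium oxidation is highly sensitive to steric hindrance: the axial CH2OH on C10 (cis to OAc and CH2OSi) is shielded by the 1,3-diaxial methyl on C4, so the equatorial one should be oxidized first, which turns C10 into a stereocentre with the aldehyde (later C9) trans and the remaining CH2OH (later C20) cis to the acetate; one equivalent of oxidant limits over-oxidation, and the aldehyde has no α-hydrogen.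

Step 10
Reactants: 14 (1S,2R,3R)-3-{[tert-butyl(diphenyl)silyl]oxymethyl}-2-formyl-2-(hydroxymethyl)-4,4-dimethylcyclohexyl acetate
Product: 16 (6S,7S,11R)-4-acetyl-11-{[tert-butyl(diphenyl)silyl]oxymethyl}-10,10-dimethyl-3-oxo-2-oxaspiro[5.5]undec-4-en-7-yl acetate, via formyl acetoacetate 15 (not isolated)
Conditions: 2,2,6-trimethyl-4H-1,3-dioxin-4-one (1.3 equiv), toluene, 110 °C; then piperidine (cat.), AcOH (cat.), 4 Å sieves, rt
Reagents that add atoms: 2,2,6-trimethyl-4H-1,3-dioxin-4-one, CC1=CC(=O)OC(C)(C)O1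
Why: Thermolysis of the dioxinone releases acetylketene, which acylates the remaining primary alcohol to the acetoacetate 15, and amine-catalysed intramolecular Knoevenagel condensation with the non-enolizable aldehyde then closes the six-membered unsaturated lactone (C8=C9) without touching a stereocentre, giving a doubly activated dienophile.

Step 11
Reactants: 17 (1E,3E)-buta-1,3-diene-1,4-diyl diacetate
Product: 19 (1E,3E)-1,4-bis[(tert-butyldimethylsilyl)oxy]buta-1,3-diene, via dilithium butadiene-1,4-diolate 18 (not isolated)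
Conditions: MeLi (4.1 equiv), THF, −78 to 0 °C; then t-BuMe2SiCl (4.5 equiv), DMPU, −78 °C to rt
Reagents that add atoms: tert-butyl(chloro)dimethylsilane, CC(C)(C)[Si](C)(C)Cl
Why: Methyllithium cleaves each enol acetate to the lithium enolate with retention of double-bond geometry, and O-silylation of the dienediolate 18 gives the electron-rich (E,E)-1,4-dioxygenated diene.

Step 12
Reactants: 16 spiro lactone dienophile; 19 (1E,3E)-1,4-bis[(tert-butyldimethylsilyl)oxy]buta-1,3-diene
Product: 20 Diels–Alder adduct: cis-fused cyclohexene on the spiro lactone with acetyl on C8, t-BuMe2SiO on C11 and C14, C12=C13, all stereocentres arranged as in the target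
Conditions: toluene, 2,6-di-tert-butyl-4-methylphenol (cat.), 80 °C, sealed tube
Reagents that add atoms: none
Why: Normal-demand Diels–Alder reaction of the alkylidene β-keto lactone with the (E,E)-diene forms C9–C11 and C8–C14 and sets four stereocentres: suprafacial addition makes the C11 and C14 oxygens cis, the Alder endo orientation of the acetyl group (spiro lactone ring exo) places both cis to the acetyl group and to H9, and the diene should approach the lactone face on the C1 side, away from the bulkier CH2OSi(t-Bu)Ph2 group on C5.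

Step 13
Reactants: 20 Diels–Alder adduct
Product: 22 C16 bromo ketone (bromoacetyl group on C8), via trimethylsilyl enol ether 21 (not isolated)
Conditions: Me3SiOTf, Et3N, CH2Cl2, 0 °C; then N-bromosuccinimide, THF, −78 °C
Reagents that add atoms: N-bromosuccinimide, O=C1CCC(=O)N1Br
Why: Soft enolization with Me3SiOTf and Et3N can occur only toward the acetyl methyl group because C8 is quaternary, and the silyl enol ether 21 is brominated by N-bromosuccinimide far faster than the ring alkene, giving the α-bromo ketone.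

Step 14
Reactants: 22 C16 bromo ketone
Product: 23 tetracyclic ketone with the bicyclo[3.2.1]octane closed (C16 = CH2; 1-OAc, 6-OSi(t-Bu)Ph2, 11- and 14-OSi(t-Bu)Me2), stereocentres as in the target
Conditions: Bu3SnH, AIBN (cat.), benzene (0.01 M), 80 °C, slow addition
Reagents that add atoms: none
Why: Tin hydride radical cyclization: the α-keto radical at C16, held over ring C by the pseudoaxial acyl group, should add 5-exo-trig to C13 through a chair-like array (attack at C12 would need a boat leading to a bicyclo[2.2.2]octane), and the C12 radical then takes hydrogen from Bu3SnH; the configuration of the new bridgehead C13 is dictated by the bridge.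

Step 15
Reactants: 23 tetracyclic ketone
Product: 26 6-O-(tert-butyldiphenylsilyl)-11,14-bis-O-(tert-butyldimethylsilyl) ether of the target, via Mannich base 24 (not isolated), via methiodide 25 (not isolated)
Conditions: LiN(SiMe3)2, THF, −78 °C; CH2=NMe2+ I−; then MeI, CH2Cl2; then aq. NaHCO3
Reagents that add atoms: N,N-dimethylmethylideneammonium iodide (Eschenmoser's salt), C=[N+](C)C.[I-]
Why: α-Methylenation through a Mannich base: the ketone can enolize only toward C16 because C8 is quaternary, the lithium enolate adds to Eschenmoser's salt, and N-methylation followed by mild base-induced elimination of trimethylamine gives the exocyclic enone; the lactone has no α-hydrogen and the acetate is less acidic than the ketone.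

Step 16
Reactants: 26 tris-silyl ether of the target
Product: 27 CNP0225182.1, (1S,5R,8R,9S,10R,11S,13S,14R)-1-acetoxy-6,11,14-trihydroxy-15-oxo-6,7-seco-ent-kaur-16-en-7,20-olide
Conditions: HF·pyridine, pyridine, THF, 0 °C to rt
Reagents that add atoms: none
Why: Fluoride cleavage of the primary and the two secondary silyl ethers under buffered, weakly acidic conditions frees O6, O11 and O14 without acetate migration, retro-aldol cleavage at C8–C14 or conjugate addition to the enone.

**Compound list**

1 | 2,3-dimethylbut-2-ene | CC(C)=C(C)C | starting material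
2 | acrolein (prop-2-enal) | C=CC=O | starting material
3 | 4,4,5-trimethylhex-5-enal | O=CCCC(C)(C)C(C)=C | intermediate
4 | rac-4,4-dimethyl-3-methylidenecyclohexan-1-ol | C=C1CC(O)CCC1(C)C | intermediate
5 | 4,4-dimethyl-3-methylidenecyclohexan-1-one | C=C1CC(=O)CCC1(C)C | intermediate
6 | rac-2-[(benzyloxy)methyl]-4,4-dimethyl-3-methylidenecyclohexan-1-one | C=C1C(COCc2ccccc2)C(=O)CCC1(C)C | intermediate
7 | 2,2-bis[(benzyloxy)methyl]-4,4-dimethyl-3-methylidenecyclohexan-1-one | C=C1C(COCc2ccccc2)(COCc2ccccc2)C(=O)CCC1(C)C | intermediate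
8 | (1S)-2,2-bis[(benzyloxy)methyl]-4,4-dimethyl-3-methylidenecyclohexan-1-ol | C(OCc1ccccc1)C2(COCc1ccccc1)[C@@H](O)CCC(C)(C)C2=C | intermediate
9 | (1S)-2,2-bis[(benzyloxy)methyl]-4,4-dimethyl-3-methylidenecyclohexyl acetate | C(OCc1ccccc1)C2(COCc1ccccc1)[C@@H](OC(C)=O)CCC(C)(C)C2=C | intermediate
10 | primary alkylborane of 9 (BH2 on C6, H on C5, C6 cis to OAc) | C(OCc1ccccc1)C2(COCc1ccccc1)[C@@H](OC(C)=O)CCC(C)(C)[C@H]2CB | intermediate
11 | (1S,3R)-2,2-bis[(benzyloxy)methyl]-3-(hydroxymethyl)-4,4-dimethylcyclohexyl acetate | C(OCc1ccccc1)C2(COCc1ccccc1)[C@@H](OC(C)=O)CCC(C)(C)[C@H]2CO | intermediate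
12 | (1S,3R)-2,2-bis[(benzyloxy)methyl]-3-{[tert-butyl(diphenyl)silyl]oxymethyl}-4,4-dimethylcyclohexyl acetate | C(OCc1ccccc1)C2(COCc1ccccc1)[C@@H](OC(C)=O)CCC(C)(C)[C@H]2CO[Si](c1ccccc1)(c1ccccc1)C(C)(C)C | intermediate
13 | (1S,3R)-3-{[tert-butyl(diphenyl)silyl]oxymethyl}-2,2-bis(hydroxymethyl)-4,4-dimethylcyclohexyl acetate | OCC2(CO)[C@@H](OC(C)=O)CCC(C)(C)[C@H]2CO[Si](c1ccccc1)(c1ccccc1)C(C)(C)C | intermediate
14 | (1S,2R,3R)-3-{[tert-butyl(diphenyl)silyl]oxymethyl}-2-formyl-2-(hydroxymethyl)-4,4-dimethylcyclohexyl acetate (CH2OH cis, CHO trans to OAc) | OC[C@]2([C@@H](OC(C)=O)CCC(C)(C)[C@H]2CO[Si](c1ccccc1)(c1ccccc1)C(C)(C)C)C=O | intermediate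
15 | (1S,2R,3R)-3-{[tert-butyl(diphenyl)silyl]oxymethyl}-2-formyl-4,4-dimethyl-2-[(3-oxobutanoyloxy)methyl]cyclohexyl acetate | CC(=O)CC(=O)OC[C@]2([C@@H](OC(C)=O)CCC(C)(C)[C@H]2CO[Si](c1ccccc1)(c1ccccc1)C(C)(C)C)C=O | intermediate
16 | (6S,7S,11R)-4-acetyl-11-{[tert-butyl(diphenyl)silyl]oxymethyl}-10,10-dimethyl-3-oxo-2-oxaspiro[5.5]undec-4-en-7-yl acetate | CC(=O)C1=C[C@]2(COC1=O)[C@@H](OC(C)=O)CCC(C)(C)[C@H]2CO[Si](c3ccccc3)(c3ccccc3)C(C)(C)C | intermediate
17 | (1E,3E)-buta-1,3-diene-1,4-diyl diacetate | CC(=O)O/C=C/C=C/OC(C)=O | starting material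
18 | dilithium (1E,3E)-buta-1,3-diene-1,4-diolate | [Li+].[Li+].[O-]/C=C/C=C/[O-] | intermediate
19 | (1E,3E)-1,4-bis[(tert-butyldimethylsilyl)oxy]buta-1,3-diene | CC(C)(C)[Si](C)(C)O/C=C/C=C/O[Si](C)(C)C(C)(C)C | intermediate
20 | Diels–Alder adduct (C8 acetyl, C11/C14 OSi(t-Bu)Me2 cis to acetyl and H9, C12=C13; C1, C5, C8, C9, C10, C11, C14 arranged as in 27) | CC(=O)[C@@]12C(=O)OC[C@]3([C@@H](OC(C)=O)CCC(C)(C)[C@H]3CO[Si](c4ccccc4)(c4ccccc4)C(C)(C)C)[C@@H]1[C@@H](O[Si](C)(C)C(C)(C)C)C=C[C@H]2O[Si](C)(C)C(C)(C)C | intermediate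
21 | trimethylsilyl enol ether of 20 (C15(OSiMe3)=C16H2) | C=C(O[Si](C)(C)C)[C@@]12C(=O)OC[C@]3([C@@H](OC(C)=O)CCC(C)(C)[C@H]3CO[Si](c4ccccc4)(c4ccccc4)C(C)(C)C)[C@@H]1[C@@H](O[Si](C)(C)C(C)(C)C)C=C[C@H]2O[Si](C)(C)C(C)(C)C | intermediate
22 | C16 bromo ketone of 20 (BrCH2–C15(=O) on C8) | BrCC(=O)[C@@]12C(=O)OC[C@]3([C@@H](OC(C)=O)CCC(C)(C)[C@H]3CO[Si](c4ccccc4)(c4ccccc4)C(C)(C)C)[C@@H]1[C@@H](O[Si](C)(C)C(C)(C)C)C=C[C@H]2O[Si](C)(C)C(C)(C)C | intermediate
23 | tetracyclic ketone, 17-nor analogue of 26 (C16 = CH2), stereocentres as in 27 | C1C(=O)[C@@]23C(=O)OC[C@]4([C@@H](OC(C)=O)CCC(C)(C)[C@H]4CO[Si](c5ccccc5)(c5ccccc5)C(C)(C)C)[C@@H]2[C@@H](O[Si](C)(C)C(C)(C)C)C[C@@H]1[C@H]3O[Si](C)(C)C(C)(C)C | intermediate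
24 | Mannich base: 16-[(dimethylamino)methyl] derivative of 23 (C16 epimers) | CN(C)CC1C(=O)[C@@]23C(=O)OC[C@]4([C@@H](OC(C)=O)CCC(C)(C)[C@H]4CO[Si](c5ccccc5)(c5ccccc5)C(C)(C)C)[C@@H]2[C@@H](O[Si](C)(C)C(C)(C)C)C[C@@H]1[C@H]3O[Si](C)(C)C(C)(C)C | intermediate
25 | methiodide of 24 (trimethylammonium iodide) | C[N+](C)(C)CC1C(=O)[C@@]23C(=O)OC[C@]4([C@@H](OC(C)=O)CCC(C)(C)[C@H]4CO[Si](c5ccccc5)(c5ccccc5)C(C)(C)C)[C@@H]2[C@@H](O[Si](C)(C)C(C)(C)C)C[C@@H]1[C@H]3O[Si](C)(C)C(C)(C)C.[I-] | intermediate
26 | 6-O-(tert-butyldiphenylsilyl)-11,14-bis-O-(tert-butyldimethylsilyl) ether of 27 | C=C1C(=O)[C@@]23C(=O)OC[C@]4([C@@H](OC(C)=O)CCC(C)(C)[C@H]4CO[Si](c5ccccc5)(c5ccccc5)C(C)(C)C)[C@@H]2[C@@H](O[Si](C)(C)C(C)(C)C)C[C@@H]1[C@H]3O[Si](C)(C)C(C)(C)C | intermediate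
27 | CNP0225182.1, (1S,5R,8R,9S,10R,11S,13S,14R)-1-acetoxy-6,11,14-trihydroxy-15-oxo-6,7-seco-ent-kaur-16-en-7,20-olide | C=C1C(=O)[C@@]23C(=O)OC[C@]4([C@@H](OC(C)=O)CCC(C)(C)[C@H]4CO)[C@@H]2[C@@H](O)C[C@@H]1[C@H]3O | target

**Step count and risks**

Total step count: 16. Longest linear sequence: 15 steps (steps 1–10 and 12–16; step 11 makes the diene).

Steps most likely to fail:

Step 9. The two CH2OH groups on C10 may not be told apart well enough by the oxidant, or the diol may be oxidized twice. Fallback, which replaces steric group selection by arms that are chemically different from the start: from ketone 5, alkylation with one equivalent of benzyl chloromethyl ether with isolation of 6, then a second alkylation with 4-methoxybenzyl chloromethyl ether, would give the racemic mixed bis-ether ketone F1. Corey–Bakshi–Shibata reduction with the (R)-oxazaborolidine should act on both enantiomers under reagent control and give two separable (S)-carbinols; the one with the hydroxyl cis to CH2OBn, alcohol F2, is kept (at most half of the material). Acetylation (acetate F3), hydroboration–oxidation (primary alcohol F4) and silylation (silyl ether F5) follow as in steps 5–7. DDQ then removes only the 4-methoxybenzyl group on the trans arm (alcohol F6), Dess–Martin oxidation gives aldehyde F7, and hydrogenolysis of the remaining benzyl ether returns hydroxy aldehyde 14.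

Step 12. The cycloaddition may be slow at the neopentyl β-carbon C9, the acyl enone unit may instead react as a heterodiene with one enol ether bond of 19, or the two lactone faces may not be distinguished well. Fallback, which brings in the two oxygens after the ring is made: from dienophile 16, Diels–Alder reaction with the smaller and more reactive (E)-1-(trimethylsilyloxy)buta-1,3-diene (its unsubstituted terminus bonds to C9) would give cycloadduct F8. Acid (TsOH, benzene, warm) removes the silyl group and dehydrates the allylic alcohol to the ring C cyclohexa-1,3-diene F9. Singlet oxygen (O2, tetraphenylporphyrin, light) should add across C11/C14 from the face opposite the lactone ring to give endoperoxide F10; thiourea reduces it to the cis-enediol F11, and t-BuMe2SiOTf/2,6-lutidine gives adduct 20.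

Step 14. The radical may close in the 6-endo mode onto C12 (bicyclo[2.2.2]octane) or be reduced before it cyclizes. Fallback, which forms C13–C16 by C–H insertion instead: from adduct 20, hydrogenation of the ring alkene (H2, Pd/C) would give the saturated methyl ketone F12. Enolate trifluoroacetylation (LiN(SiMe3)2, CF3CO2CH2CF3) gives the trifluoroacetyl ketone F13, and diazo transfer with methanesulfonyl azide and Et3N gives the diazo ketone F14. Rh2(OAc)4 then brings about 1,5-insertion of the carbenoid into the axial C13–H bond, the only C–H bond within reach of the axial acyl group, to give ketone 23.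

Further compounds
F1 | step 9 | rac-2-[(benzyloxy)methyl]-2-{[(4-methoxybenzyl)oxy]methyl}-4,4-dimethyl-3-methylidenecyclohexan-1-one | C=C1C(COCc2ccccc2)(COCc2ccc(OC)cc2)C(=O)CCC1(C)C
F2 | step 9 | (1S,2S)-2-[(benzyloxy)methyl]-2-{[(4-methoxybenzyl)oxy]methyl}-4,4-dimethyl-3-methylidenecyclohexan-1-ol (OH cis to CH2OBn) | C(OCc1ccccc1)[C@]2([C@@H](O)CCC(C)(C)C2=C)COCc1ccc(OC)cc1
F3 | step 9 | acetate of F2 | C(OCc1ccccc1)[C@]2([C@@H](OC(C)=O)CCC(C)(C)C2=C)COCc1ccc(OC)cc1
F4 | step 9 | primary alcohol from F3 (CH2OH on C5, cis to OAc) | C(OCc1ccccc1)[C@]2([C@@H](OC(C)=O)CCC(C)(C)[C@H]2CO)COCc1ccc(OC)cc1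
F5 | step 9 | tert-butyldiphenylsilyl ether of F4 | C(OCc1ccccc1)[C@]2([C@@H](OC(C)=O)CCC(C)(C)[C@H]2CO[Si](c3ccccc3)(c3ccccc3)C(C)(C)C)COCc1ccc(OC)cc1
F6 | step 9 | alcohol from F5 after loss of the 4-methoxybenzyl group (CH2OH trans to OAc) | C(OCc1ccccc1)[C@]2([C@@H](OC(C)=O)CCC(C)(C)[C@H]2CO[Si](c3ccccc3)(c3ccccc3)C(C)(C)C)CO
F7 | step 9 | aldehyde from F6 (O-benzyl ether of 14) | C(OCc1ccccc1)[C@]2([C@@H](OC(C)=O)CCC(C)(C)[C@H]2CO[Si](c3ccccc3)(c3ccccc3)C(C)(C)C)C=O
F8 | step 12 | Diels–Alder adduct of 16 with (E)-1-(trimethylsilyloxy)buta-1,3-diene (OSiMe3 on C14, C12=C13) | CC(=O)[C@@]12C(=O)OC[C@]3([C@@H](OC(C)=O)CCC(C)(C)[C@H]3CO[Si](c4ccccc4)(c4ccccc4)C(C)(C)C)[C@@H]1CC=C[C@H]2O[Si](C)(C)C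
F9 | step 12 | ring C cyclohexa-1,3-diene (C11=C12–C13=C14) | CC(=O)[C@@]12C(=O)OC[C@]3([C@@H](OC(C)=O)CCC(C)(C)[C@H]3CO[Si](c4ccccc4)(c4ccccc4)C(C)(C)C)[C@@H]1C=CC=C2
F10 | step 12 | C11,C14-endoperoxide of F9 (oxygens cis to the acetyl group) | CC(=O)[C@@]12C(=O)OC[C@]3([C@@H](OC(C)=O)CCC(C)(C)[C@H]3CO[Si](c4ccccc4)(c4ccccc4)C(C)(C)C)[C@@H]1[C@@H]5C=C[C@H]2OO5
F11 | step 12 | C11,C14-cis-enediol (bis-desilyl 20) | CC(=O)[C@@]12C(=O)OC[C@]3([C@@H](OC(C)=O)CCC(C)(C)[C@H]3CO[Si](c4ccccc4)(c4ccccc4)C(C)(C)C)[C@@H]1[C@@H](O)C=C[C@H]2O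
F12 | step 14 | 12,13-dihydro derivative of 20 | CC(=O)[C@@]12C(=O)OC[C@]3([C@@H](OC(C)=O)CCC(C)(C)[C@H]3CO[Si](c4ccccc4)(c4ccccc4)C(C)(C)C)[C@@H]1[C@@H](O[Si](C)(C)C(C)(C)C)CC[C@H]2O[Si](C)(C)C(C)(C)C
F13 | step 14 | C16-trifluoroacetyl derivative of F12 | FC(F)(F)C(=O)CC(=O)[C@@]12C(=O)OC[C@]3([C@@H](OC(C)=O)CCC(C)(C)[C@H]3CO[Si](c4ccccc4)(c4ccccc4)C(C)(C)C)[C@@H]1[C@@H](O[Si](C)(C)C(C)(C)C)CC[C@H]2O[Si](C)(C)C(C)(C)C
F14 | step 14 | C16 diazo ketone of F12 | [N-]=[N+]=CC(=O)[C@@]12C(=O)OC[C@]3([C@@H](OC(C)=O)CCC(C)(C)[C@H]3CO[Si](c4ccccc4)(c4ccccc4)C(C)(C)C)[C@@H]1[C@@H](O[Si](C)(C)C(C)(C)C)CC[C@H]2O[Si](C)(C)C(C)(C)C
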